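**Assumption:** I read the SMILES literally as a 3‑aryloxychromone (a C3–O–aryl ether, not a 3‑aryl isoflavone). The molecule has no stereocentres, so there is no stereochemistry to set.

## Retrosynthetic overview
- Target (11) ⇒ C3–O bond and pyranone ring formed together by an anodic radical cross‑coupling/annulation of an o‑hydroxyaryl enaminone (6) with a bis‑MOM‑protected hydroxyquinol phenol (9).
- Enaminone 6 ⇐ 2',4'‑dihydroxy‑3',5'‑diprenylacetophenone (5) ⇐ resorcinol (acylation, then C‑prenylation).
- Phenol 9 ⇐ resorcinol (Vilsmeier formylation, bis‑MOM protection, Dakin‑type oxidation).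
- Ring order: the A‑ring (resorcinol) and B‑ring (second resorcinol) exist from the start. The pyranone ring closes in the key step (Step 7), and the last step is MOM removal.

## Route

**Step 1**
Reactants: 1 resorcinol; 2 acetic acid
Product: 3 2',4'‑dihydroxyacetophenone
Conditions: BF3·OEt2, 90 °C, 1.5 h
Reagents that add atoms: none (acetic acid is reactant 2)
Why: Friedel–Crafts/Hoesch‑type acylation occurs para to one OH, the most activated position, and the 2'‑OH is chelated to the carbonyl.

**Step 2**
Reactants: 3; 4 prenyl bromide (1‑bromo‑3‑methylbut‑2‑ene)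
Product: 5 1‑(2,4‑dihydroxy‑3,5‑bis(3‑methylbut‑2‑enyl)phenyl)ethan‑1‑one
Conditions: 4 (2.5 equiv), KOH (3 equiv), MeOH, 0 °C → rt, 12 h; chromatographic separation
Reagents that add atoms: none (prenyl bromide is reactant 4)
Why: Phenoxide C‑alkylation (ortho/para to O⁻) goes at the two free positions that are ortho to the 4'‑OH (C3' and C5'), giving the 6,8‑diprenyl pattern of the chromone after ring closure. The yield is modest because of O‑alkylation and mono‑prenyl by‑products.

**Step 3**
Reactants: 5
Product: 6 (E)‑3‑(dimethylamino)‑1‑(2,4‑dihydroxy‑3,5‑diprenylphenyl)prop‑2‑en‑1‑one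
Conditions: DMF‑DMA, toluene, 90 °C, 6 h
Reagents that add atoms: DMF‑DMA, CN(C)C(OC)OC (supplies the C2 and C3 carbons plus NMe2)
Why: Condensation of the acetyl CH3 with the DMF acetal gives the push–pull enaminone. The chelated 2'‑OH stays free for later cyclization, and the hindered 4'‑OH between two prenyls is not methylated.

**Step 4**
Reactants: 1 resorcinol
Product: 7 2,4‑dihydroxybenzaldehyde
Conditions: POCl3, DMF, MeCN, 0 °C → rt, then H2O workup
Reagents that add atoms: DMF, CN(C)C=O (supplies CHO); water, O
Why: Vilsmeier–Haack formylation occurs para to one OH and ortho to the other.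

**Step 5**
Reactants: 7
Product: 8 2,4‑bis(methoxymethoxy)benzaldehyde
Conditions: MOMCl (2.5 equiv), i‑Pr2NEt, CH2Cl2, 0 °C → rt
Reagents that add atoms: MOMCl, COCCl
Why: Both phenols are capped as MOM acetals, which survive the oxidation in Step 6 and the radical conditions in Step 7.

**Step 6**
Reactants: 8
Product: 9 2,4‑bis(methoxymethoxy)phenol
Conditions: (i) mCPBA, CH2Cl2, 0 °C → rt; (ii) K2CO3, MeOH, rt
Reagents that add atoms: mCPBA, O=C(OO)c1cccc(Cl)c1 (one O atom is inserted)
Why: Dakin‑type Baeyer–Villiger oxidation gives aryl migration for this electron‑rich aldehyde, forming the aryl formate, which methanolysis converts to the phenol. The OH ends up ortho to one OMOM and para to the other, which is the pattern of the B‑ring.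

**Step 7 (key radical step)**
Reactants: 6; 9 (2.5 equiv)
Product: 10 7‑hydroxy‑6,8‑diprenyl‑3‑[2,4‑bis(methoxymethoxy)phenoxy]‑4H‑chromen‑4‑one
Conditions: undivided cell, graphite(+)/Pt(−), 5 mA (about 3 F/mol), nBu4NPF6, MeCN/HFIP 4:1, 2,6‑lutidine, rt
Reagents that add atoms: none
Why: **Proposed new method:** Anodic oxidation selectively removes an electron (and, with lutidine, a proton) from the most oxidizable species, phenol 9, giving a persistent, electrophilic 2,4‑dialkoxyphenoxyl radical. This radical adds through oxygen to the nucleophilic α‑carbon of the enaminone 6, giving a captodative α‑amino radical, which is oxidized to the iminium. The 2'‑OH then closes onto the iminium carbon, and loss of HNMe2 gives the chromone. The closest known reaction types are oxidative radical cascade cyclizations of o‑hydroxyaryl enaminones to 3‑substituted chromones (sulfenyl, seleno) and phenoxyl‑radical cross‑coupling. Electrolysis is chosen over persulfate because prenyl alkenes survive at these potentials, whereas SO4•⁻ would attack them. The hindered, acyl‑deactivated 7‑OH between two prenyls is oxidized only slowly. No stereocentre is formed.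

**Step 8**
Reactants: 10
Product: 11 Eryvarin F (7‑hydroxy‑3‑(2,4‑dihydroxyphenoxy)‑6,8‑diprenylchromone)
Conditions: 3 M HCl, THF/MeOH 1:1, 40 °C, 6 h
Reagents that add atoms: none
Why: Acid hydrolysis of the two MOM acetals releases CH2O and MeOH. The aryl‑C prenyl groups, the chromone and the aryl ether tolerate dilute acid at this temperature. Both MOM groups leave and nothing else changes, so the final product is the target.

## Checks
- **Structure:** 11 has the chromone core, a 7‑OH, 6‑ and 8‑prenyl groups, and a 3‑O‑aryl group. The aryl has O‑link at C1 with OH at C2 and C4, matching Oc3ccc(O)cc3O.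
- **Atom balance for Step 7:** C21H29NO3 (6) + C10H14O5 (9) − HNMe2 − 2H = C29H34O8 (10). Removing two MOM groups (2 × C2H4O) gives C25H26O6, the target.
- **Starting materials:** every starting material has ≤8 heavy atoms (resorcinol 8, acetic acid 4, prenyl bromide 6).
- **Stereochemistry:** the target is achiral, so nothing can be scrambled.

## Compound list
1 | resorcinol | Oc1cccc(O)c1 | starting material
2 | acetic acid | CC(=O)O | starting material
3 | 2',4'‑dihydroxyacetophenone | CC(=O)c1ccc(O)cc1O | intermediate
4 | prenyl bromide | CC(C)=CCBr | starting material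
5 | 2',4'‑dihydroxy‑3',5'‑diprenylacetophenone | CC(=O)c1cc(CC=C(C)C)c(O)c(CC=C(C)C)c1O | intermediate
6 | (E)‑enaminone of 5 | CN(C)/C=C/C(=O)c1cc(CC=C(C)C)c(O)c(CC=C(C)C)c1O | intermediate
7 | 2,4‑dihydroxybenzaldehyde | O=Cc1ccc(O)cc1O | intermediate
8 | 2,4‑bis(MOM‑oxy)benzaldehyde | COCOc1ccc(C=O)c(OCOC)c1 | intermediate
9 | 2,4‑bis(MOM‑oxy)phenol | COCOc1ccc(O)c(OCOC)c1 | intermediate
10 | bis‑MOM chromone | CC(C)=CCc1cc2c(=O)c(Oc3ccc(OCOC)cc3OCOC)coc2c(CC=C(C)C)c1O | intermediate
11 | Eryvarin F | CC(C)=CCc1cc2c(=O)c(Oc3ccc(O)cc3O)coc2c(CC=C(C)C)c1O | target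

**Total steps:** 8. **Longest linear sequence:** 5 (Steps 1, 2, 3, 7, 8; the ring‑B branch, Steps 4–6 then 7, 8, is also 5).

## Three steps most likely to fail
1. **Step 7 (anodic O‑coupling).** Phenoxyl radical C‑coupling instead of O‑coupling, or phenol dimerization, could dominate.
   Fallback: treat 6 with I2 to give the 3‑iodochromone, MOM‑protect the 7‑OH, and do a Cu‑catalysed Ullmann C–O coupling with 9 (CuI, N,N‑dimethylglycine, Cs2CO3, 110 °C). This is a thermal, two‑electron route, not a radical one.
2. **Step 2 (prenylation selectivity).** O‑prenylation and mono‑prenyl products lower the yield of the 3',5'‑diprenyl compound.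
   Fallback: 4'‑O‑prenylate, then Claisen rearrange (PhNEt2, 200 °C) to the 3'‑prenyl compound, and repeat the sequence for C5'.
3. **Step 8 (MOM removal).** Acid could cyclize a prenyl group onto its neighbouring phenol OH to give a chroman.
   Fallback: carry ring B as bis‑TBS ethers (TBSCl, imidazole in Step 5) and remove them at the end with buffered TBAF/AcOH at 0 °C, with no acid at any point.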